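0.355 was the reach of the south-east run at its last reading, reach being the natural logarithm of electrophile charged over electrophile left. For the second-order step of electrophile with nucleophile, reach counts the rate constant times free nucleophile summed over time, and that nucleophile concentration changes as the run goes on.

| flask | electrophile | nucleophile | free base | remark | time |
|---|---|---|---|---|---|
| west | 0.40 M | 0.64 M | 0.96 M | run made earlier |  |
| south-west | 0.60 M | 0.64 M | 0.96 M | run made earlier |  |
| south-east | 0.80 M | 0.64 M | 1.9 M | run made earlier |  |
| flask | 0.80 M | 0.640 M | 0.960 M |  | 80 min |

- west (time / min: electrophile / %, product / %): 4.00: 83.6, 15.9; 8.00: 77.0, 23.6; 20.0: 66.3, 34.2; 50.0: 58.3, 42.0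
- south-west (time / min: electrophile / %, product / %): 4.00: 86.0, 14.2; 8.00: 77.8, 20.7; 20.0: 70.3, 29.9; 50.0: 65.8, 34.1
- south-east (time / min: electrophile / %, product / %): 6.00: 82.2, 16.8; 15.0: 75.9, 25.4; 30.0: 71.5, 28.8; 50.0: 70.1, 29.8

(scatter of a reading: 0.5 percentage points)

- reactions considered so far: 2 nucleophile -> homo dimer; acid set free + free base <-> salt of the base; electrophile + nucleophile -> acid set free + product; nucleophile + acid set free <-> protonated nucleophile
- the earlier runs do not show how much of nucleophile is bound; that part of a forecast is a guess

1. part of the electrophile that has reacted at 80 min
2. share of the unused nucleophile that is free and not bound as protonated nucleophile, at 80 min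

I built a ladder from the south-east readings. On the lowest rung, the pace up to the first reading would have delivered that reach in 10.9 min. On the highest, the creep of 9.89 × 10⁻⁴ min⁻¹ between the last two readings needed 359 min to add as much again. The asked 80 min lay between them, so I expected a stalled flask, creeping.

Setting the west reach of 0.540 against the south-east one gave an apparent order of 0.603 in equivalents of nucleophile. That order put the south-west reach at 0.423, and the readings gave 0.419. This flask has the south-east equivalents, so I added the creep up to 80 min and reckoned a reach of 0.385, or 31.9% reacted. The runs do not show how much of the nucleophile is bound, so I set no number of my own for the free share.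

The forecast gave 31% (28% to 35%) and 85% free (55% to 98%), holding that “base has little kinetic effect while it stays in excess”.

The flask gave 31.5% reacted, a reach of 0.378, and 5.23% free.

    2 nucleophile → homo dimer (k = 0.00160 L mol⁻¹ s⁻¹)
    acid set free + free base ⇌ salt of the base (K = 130 L mol⁻¹, k = 0.00230 L mol⁻¹ s⁻¹)
    electrophile + nucleophile → acid set free + product (k = 0.00150 L mol⁻¹ s⁻¹)
    nucleophile + acid set free ⇌ protonated nucleophile, settled at all times (K = 2100 L mol⁻¹)

The neighbour flask was charged with 0.26 M of nucleophile, which is 0.325 equiv, with the other charges and the time held. The same reckoning scaled my reach at 80 min by the ratio of nucleophile charges raised to the apparent order, giving 0.224, or 20.0% reacted. That neighbour flask reacted 16.7%, a reach of 0.183.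

Readings and results are calculated with made-up constants; scatter was added.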